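**Retrosynthetic overview** (target chain numbered C1 = lactone carbonyl to C12 = methyl; oxolane = C7–C8–C9–C10–O)
1. Late disconnections: caffeate ester at C11–O; dihydropyranone by ring-closing metathesis of a C5 acrylate; C4–C5 by asymmetric allylation of a C5 aldehyde; C11 carbinol by reduction of a methyl ketone.
2. The C5 aldehyde and C11 methyl ketone come from ozonolysis of a temporary C5=C11 alkene in a 4-methyl-8-oxabicyclo[3.2.1]oct-3-en-2-ol, whose carbinol is C6.
3. That bicycle comes from a [5+2] cycloaddition of 5-methyl-3-oxidopyrylium with ethylene, which forms C7–C8 and C9–C10 together and fixes the cis-2,5 relation of the oxolane.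
4. Enabling feature: the oxolane oxygen is flanked by two CH carbons (C7, C10), each bearing an oxygenated carbon (C6, C11), with an unsubstituted C8–C9 unit. C6–C7–O–C10–C11(–C12) therefore maps onto C3(O-)–C2–O+–C6–C5(CH3) of an oxidopyrylium, with C5 as its C4.
5. Ring order: furan, then pyranone (Achmatowicz), then oxolane plus seven-membered carbocycle (key step), then cleavage of the carbocycle, then dihydropyranone (metathesis).

Key step: step 5

Remark on the chemistry: compounds 5, 6, 9 and 10 are racemic. 9 and 10 are drawn and named (prefix rac) as the enantiomer carried on after step 7; the acetal centre of 5 and 6 is left undefined because step 5 destroys it.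

**Step 1**
Reactants: 1 4-bromofuran-2-carbaldehyde; 2 methylboronic acid
Product: 3 4-methylfuran-2-carbaldehyde
Conditions: PdCl2(dppf) (3 mol%), K2CO3, dioxane/H2O, 90 °C
Reagents that add atoms: none
Why: Suzuki–Miyaura coupling of the heteroaryl bromide with methylboronic acid should tolerate the aldehyde and involves no stereocentre.

**Step 2**
Reactants: 3 4-methylfuran-2-carbaldehyde
Product: 4 (4-methylfuran-2-yl)methanol
Conditions: NaBH4, MeOH, 0 °C
Reagents that add atoms: none
Why: Borohydride reduction of the aldehyde gives the primary furfuryl alcohol needed for the ring expansion.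

**Step 3**
Reactants: 4 (4-methylfuran-2-yl)methanol
Product: 5 rac-6-hydroxy-5-methyl-2H-pyran-3(6H)-one
Conditions: mCPBA, CH2Cl2, 0 °C to rt
Reagents that add atoms: mCPBA, OOC(=O)c1cccc(Cl)c1
Why: Achmatowicz oxidative ring expansion, in which peracid oxidation opens the furan to the cis-enedione and the primary alcohol closes onto the aldehyde to give the hemiacetal (racemic; centre lost in step 5).

**Step 4**
Reactants: 5 rac-6-hydroxy-5-methyl-2H-pyran-3(6H)-one
Product: 6 rac-3-methyl-5-oxo-5,6-dihydro-2H-pyran-2-yl acetate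
Conditions: Ac2O, pyridine, DMAP (cat.), CH2Cl2, 0 °C
Reagents that add atoms: acetic anhydride, CC(=O)OC(C)=O
Why: O-Acetylation turns the anomeric hydroxyl into the leaving group required for ylide generation.

**Step 5**
Reactants: 6 rac-3-methyl-5-oxo-5,6-dihydro-2H-pyran-2-yl acetate; 7 ethylene
Product: 9 rac-(1R,5S)-4-methyl-8-oxabicyclo[3.2.1]oct-3-en-2-one, via 5-methyl-3-oxidopyrylium 8 (not isolated)
Conditions: C2H4 (50 bar), N-methylmorpholine (1.5 equiv), MeCN, 60 °C, autoclave
Reagents that add atoms: none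
Why: Proposed new method: N-methylmorpholine removes a proton next to the ketone of 6 and acetate leaves from the acetal carbon, which gives the aromatic zwitterion 8, a cyclic carbonyl ylide that should add ethylene in a concerted suprafacial [5+2] (4π + 2π) cycloaddition across the two carbons that flank the ring oxygen; the closest known reaction type is the oxidopyrylium–alkene [5+2] cycloaddition, established between molecules for acrylates, vinyl ethers, styrenes and norbornene and within one molecule for unactivated terminal alkenes, so that only ethylene itself as the 2π partner is new. Both new rings, the oxolane (oxygen, the two bridgeheads, the two ethylene carbons) and the seven-membered carbocycle, are closed by the cycloaddition itself and not by a stepwise exo or endo cyclisation. The two new stereocentres are the bridgeheads: their cis relation is dictated by bond formation on one face of the planar ylide, and since no enantiofacial bias exists 9 should form as the racemate, the absolute configuration being selected in step 7. The selectivity needed is cycloaddition over dimerisation of 8, which the high ethylene concentration under pressure, the slow release of 8 by a weak base and the methyl group next to one ylide terminus should secure. Ethylene is symmetric, so neither regioisomers nor endo/exo isomers can arise.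

**Step 6**
Reactants: 9 rac-(1R,5S)-4-methyl-8-oxabicyclo[3.2.1]oct-3-en-2-one
Product: 10 rac-(1R,2R,5S)-4-methyl-8-oxabicyclo[3.2.1]oct-3-en-2-ol
Conditions: NaBH4, CeCl3·7H2O, MeOH, -78 °C to 0 °C
Reagents that add atoms: none
Why: Luche 1,2-reduction, in which hydride should attack from the exo face beside the oxygen bridge because the two-carbon bridge shields the endo face, giving the endo alcohol and thus the C6 configuration (threo to C7).

**Step 7**
Reactants: 10 rac-(1R,2R,5S)-4-methyl-8-oxabicyclo[3.2.1]oct-3-en-2-ol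
Product: 11 (1R,2R,5S)-4-methyl-8-oxabicyclo[3.2.1]oct-3-en-2-yl acetate
Conditions: immobilised Burkholderia cepacia lipase, vinyl acetate, t-BuOMe, 30 °C, to about half conversion
Reagents that add atoms: vinyl acetate, CC(=O)OC=C
Why: Lipase-catalysed kinetic resolution by irreversible transacetylation, in which the empirical size rule for lipases (bridgehead carbon as large, vinylic CH as medium substituent) predicts faster acylation of the (2R) enantiomer, so that 11 should be separable from the unreacted enantiomer by chromatography.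

**Step 8**
Reactants: 11 (1R,2R,5S)-4-methyl-8-oxabicyclo[3.2.1]oct-3-en-2-yl acetate
Product: 12 (1R,2R,5S)-4-methyl-8-oxabicyclo[3.2.1]oct-3-en-2-ol
Conditions: K2CO3 (cat.), MeOH, rt
Reagents that add atoms: none
Why: Base-catalysed transesterification with methanol removes the acetate without touching a stereocentre.

**Step 9**
Reactants: 12 (1R,2R,5S)-4-methyl-8-oxabicyclo[3.2.1]oct-3-en-2-ol
Product: 13 tert-butyldimethyl{[(1R,2R,5S)-4-methyl-8-oxabicyclo[3.2.1]oct-3-en-2-yl]oxy}silane
Conditions: TBSCl, imidazole, DMF, rt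
Reagents that add atoms: tert-butyldimethylsilyl chloride, CC(C)(C)[Si](C)(C)Cl
Why: Silylation of the secondary alcohol gives an ether that should survive ozone, allylborane, acylation, metathesis and borane reduction.

**Step 10**
Reactants: 13 tert-butyldimethyl{[(1R,2R,5S)-4-methyl-8-oxabicyclo[3.2.1]oct-3-en-2-yl]oxy}silane
Product: 15 (2S)-2-[(2R,5S)-5-acetyloxolan-2-yl]-2-[(tert-butyldimethylsilyl)oxy]acetaldehyde, via ozonide 14 (not isolated)
Conditions: O3, CH2Cl2, -78 °C; then PPh3, -78 °C to rt
Reagents that add atoms: ozone, [O-][O+]=O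
Why: Ozonolysis with reductive work-up cleaves the trisubstituted ring alkene into the C5 aldehyde and the C11 methyl ketone, releasing the cis-2,5-disubstituted oxolane without touching a stereocentre.

**Step 11**
Reactants: 15 (2S)-2-[(2R,5S)-5-acetyloxolan-2-yl]-2-[(tert-butyldimethylsilyl)oxy]acetaldehyde; 16 (+)-B-allyldiisopinocampheylborane (reagent derived from (-)-α-pinene, commercial solution)
Product: 17 1-[(2S,5R)-5-[(1R,2R)-1-[(tert-butyldimethylsilyl)oxy]-2-hydroxypent-4-en-1-yl]oxolan-2-yl]ethan-1-one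
Conditions: 16 (1.2 equiv), Et2O, -78 °C; then H2O2, pH 7 phosphate buffer, MeOH, 0 °C
Reagents that add atoms: none
Why: Brown allylboration through a closed chair transition state, in which the reagent from (-)-α-pinene should add to the Re face of the aldehyde to set (5R), reinforced by the Felkin–Anh preference of the α-silyloxy aldehyde for the 5,6-anti product, while the methyl ketone reacts far more slowly at -78 °C.

**Step 12**
Reactants: 17 1-[(2S,5R)-5-[(1R,2R)-1-[(tert-butyldimethylsilyl)oxy]-2-hydroxypent-4-en-1-yl]oxolan-2-yl]ethan-1-one; 18 acryloyl chloride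
Product: 19 (4R,5S)-5-[(2R,5S)-5-acetyloxolan-2-yl]-5-[(tert-butyldimethylsilyl)oxy]pent-1-en-4-yl prop-2-enoate
Conditions: i-Pr2NEt, DMAP (cat.), CH2Cl2, -78 °C to 0 °C
Reagents that add atoms: none
Why: O-Acylation of the secondary alcohol with the acid chloride installs the acrylate with retention at C5.

**Step 13**
Reactants: 19 (4R,5S)-5-[(2R,5S)-5-acetyloxolan-2-yl]-5-[(tert-butyldimethylsilyl)oxy]pent-1-en-4-yl prop-2-enoate
Product: 20 (6R)-6-[(S)-[(2R,5S)-5-acetyloxolan-2-yl][(tert-butyldimethylsilyl)oxy]methyl]-5,6-dihydro-2H-pyran-2-one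
Conditions: second-generation Grubbs catalyst RuCl2(=CHPh)(PCy3)(H2IMes) (5 mol%), CH2Cl2, 40 °C
Reagents that add atoms: none
Why: Ring-closing metathesis of the acrylate with the terminal alkene closes the α,β-unsaturated δ-lactone with loss of ethylene, the six-membered ring allowing only the cis alkene.

**Step 14**
Reactants: 20 (6R)-6-[(S)-[(2R,5S)-5-acetyloxolan-2-yl][(tert-butyldimethylsilyl)oxy]methyl]-5,6-dihydro-2H-pyran-2-one
Product: 21 (6R)-6-[(S)-[(tert-butyldimethylsilyl)oxy][(2R,5S)-5-[(1S)-1-hydroxyethyl]oxolan-2-yl]methyl]-5,6-dihydro-2H-pyran-2-one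
Conditions: (R)-2-methyl-CBS-oxazaborolidine (20 mol%), catecholborane, toluene, -78 °C; then MeOH, pH 7 buffer
Reagents that add atoms: none
Why: Corey–Bakshi–Shibata reduction, in which the (R)-oxazaborolidine (methyl as small, oxolanyl as large group) should deliver hydride to the face that gives the (11S) alcohol, in line with the Felkin–Anh preference for the threo product, while catecholborane at -78 °C should leave the conjugated lactone alone.

**Step 15**
Reactants: 22 caffeic acid
Product: 24 (2E)-3-{3,4-bis[(tert-butyldimethylsilyl)oxy]phenyl}prop-2-enoic acid, via silyl ester 23 (not isolated)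
Conditions: TBSCl (3.3 equiv), imidazole, DMF, rt; then AcOH/THF/H2O, rt
Reagents that add atoms: tert-butyldimethylsilyl chloride, CC(C)(C)[Si](C)(C)Cl
Why: Exhaustive silylation followed by selective hydrolysis of the labile silyl ester should leave both phenols protected and the acid free.

**Step 16**
Reactants: 21 (6R)-6-[(S)-[(tert-butyldimethylsilyl)oxy][(2R,5S)-5-[(1S)-1-hydroxyethyl]oxolan-2-yl]methyl]-5,6-dihydro-2H-pyran-2-one; 24 (2E)-3-{3,4-bis[(tert-butyldimethylsilyl)oxy]phenyl}prop-2-enoic acid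
Product: 25 (1S)-1-[(2S,5R)-5-[(S)-[(tert-butyldimethylsilyl)oxy][(2R)-6-oxo-3,6-dihydro-2H-pyran-2-yl]methyl]oxolan-2-yl]ethyl (2E)-3-{3,4-bis[(tert-butyldimethylsilyl)oxy]phenyl}prop-2-enoate
Conditions: EDC·HCl, DMAP, CH2Cl2, 0 °C to rt
Reagents that add atoms: none
Why: Steglich esterification (carbodiimide activation, DMAP acyl transfer) acylates the C11 alcohol with retention of configuration.

**Step 17**
Reactants: 25 (1S)-1-[(2S,5R)-5-[(S)-[(tert-butyldimethylsilyl)oxy][(2R)-6-oxo-3,6-dihydro-2H-pyran-2-yl]methyl]oxolan-2-yl]ethyl (2E)-3-{3,4-bis[(tert-butyldimethylsilyl)oxy]phenyl}prop-2-enoate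
Product: 26 (1S)-1-[(2S,5R)-5-[(S)-hydroxy[(2R)-6-oxo-3,6-dihydro-2H-pyran-2-yl]methyl]oxolan-2-yl]ethyl (2E)-3-(3,4-dihydroxyphenyl)prop-2-enoate
Conditions: HF·pyridine, pyridine, THF, 0 °C to rt
Reagents that add atoms: none
Why: Fluoride-mediated cleavage of the two aryl and the one secondary alkyl silyl ether under weakly acidic conditions should spare the cinnamate, the unsaturated lactone and the catechol.

**Compound list**
1 | 4-bromofuran-2-carbaldehyde | O=Cc1cc(Br)co1 | starting material
2 | methylboronic acid | CB(O)O | starting material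
3 | 4-methylfuran-2-carbaldehyde | Cc1coc(C=O)c1 | intermediate
4 | (4-methylfuran-2-yl)methanol | Cc1coc(CO)c1 | intermediate
5 | rac-6-hydroxy-5-methyl-2H-pyran-3(6H)-one | CC1=CC(=O)COC1O | intermediate
6 | rac-3-methyl-5-oxo-5,6-dihydro-2H-pyran-2-yl acetate | CC1=CC(=O)COC1OC(C)=O | intermediate
7 | ethylene | C=C | starting material
8 | 5-methyl-3-oxidopyrylium | Cc1c[o+]cc([O-])c1 | intermediate (not isolated)
9 | rac-(1R,5S)-4-methyl-8-oxabicyclo[3.2.1]oct-3-en-2-one | CC1=CC(=O)[C@H]2CC[C@@H]1O2 | intermediate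
10 | rac-(1R,2R,5S)-4-methyl-8-oxabicyclo[3.2.1]oct-3-en-2-ol | CC1=C[C@@H](O)[C@H]2CC[C@@H]1O2 | intermediate
11 | (1R,2R,5S)-4-methyl-8-oxabicyclo[3.2.1]oct-3-en-2-yl acetate | CC1=C[C@@H](OC(C)=O)[C@H]2CC[C@@H]1O2 | intermediate
12 | (1R,2R,5S)-4-methyl-8-oxabicyclo[3.2.1]oct-3-en-2-ol | CC1=C[C@@H](O)[C@H]2CC[C@@H]1O2 | intermediate
13 | tert-butyldimethyl{[(1R,2R,5S)-4-methyl-8-oxabicyclo[3.2.1]oct-3-en-2-yl]oxy}silane | CC1=C[C@@H](O[Si](C)(C)C(C)(C)C)[C@H]2CC[C@@H]1O2 | intermediate
14 | ozonide of 13 (1,2,4-trioxolane on the former alkene carbons, isomer mixture at these two carbons) | CC12OC(OO1)[C@@H](O[Si](C)(C)C(C)(C)C)[C@H]1CC[C@@H]2O1 | intermediate (not isolated)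
15 | (2S)-2-[(2R,5S)-5-acetyloxolan-2-yl]-2-[(tert-butyldimethylsilyl)oxy]acetaldehyde | CC(=O)[C@@H]1CC[C@H]([C@H](O[Si](C)(C)C(C)(C)C)C=O)O1 | intermediate
16 | (+)-B-allyldiisopinocampheylborane | C=CCB([C@H]1C[C@H]2C[C@@H]([C@@H]1C)C2(C)C)[C@H]1C[C@H]2C[C@@H]([C@@H]1C)C2(C)C | starting material
17 | 1-[(2S,5R)-5-[(1R,2R)-1-[(tert-butyldimethylsilyl)oxy]-2-hydroxypent-4-en-1-yl]oxolan-2-yl]ethan-1-one | CC(=O)[C@@H]1CC[C@H]([C@H](O[Si](C)(C)C(C)(C)C)[C@H](O)CC=C)O1 | intermediate
18 | acryloyl chloride | C=CC(=O)Cl | starting material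
19 | (4R,5S)-5-[(2R,5S)-5-acetyloxolan-2-yl]-5-[(tert-butyldimethylsilyl)oxy]pent-1-en-4-yl prop-2-enoate | CC(=O)[C@@H]1CC[C@H]([C@H](O[Si](C)(C)C(C)(C)C)[C@H](OC(=O)C=C)CC=C)O1 | intermediate
20 | (6R)-6-[(S)-[(2R,5S)-5-acetyloxolan-2-yl][(tert-butyldimethylsilyl)oxy]methyl]-5,6-dihydro-2H-pyran-2-one | CC(=O)[C@@H]1CC[C@H]([C@H](O[Si](C)(C)C(C)(C)C)[C@H]2CC=CC(=O)O2)O1 | intermediate
21 | (6R)-6-[(S)-[(tert-butyldimethylsilyl)oxy][(2R,5S)-5-[(1S)-1-hydroxyethyl]oxolan-2-yl]methyl]-5,6-dihydro-2H-pyran-2-one | C[C@H](O)[C@@H]1CC[C@H]([C@H](O[Si](C)(C)C(C)(C)C)[C@H]2CC=CC(=O)O2)O1 | intermediate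
22 | caffeic acid | OC(=O)/C=C/c1ccc(O)c(O)c1 | starting material
23 | tert-butyldimethylsilyl (2E)-3-{3,4-bis[(tert-butyldimethylsilyl)oxy]phenyl}prop-2-enoate | CC(C)(C)[Si](C)(C)OC(=O)/C=C/c1ccc(O[Si](C)(C)C(C)(C)C)c(O[Si](C)(C)C(C)(C)C)c1 | intermediate (not isolated)
24 | (2E)-3-{3,4-bis[(tert-butyldimethylsilyl)oxy]phenyl}prop-2-enoic acid | OC(=O)/C=C/c1ccc(O[Si](C)(C)C(C)(C)C)c(O[Si](C)(C)C(C)(C)C)c1 | intermediate
25 | (1S)-1-[(2S,5R)-5-[(S)-[(tert-butyldimethylsilyl)oxy][(2R)-6-oxo-3,6-dihydro-2H-pyran-2-yl]methyl]oxolan-2-yl]ethyl (2E)-3-{3,4-bis[(tert-butyldimethylsilyl)oxy]phenyl}prop-2-enoate | C[C@H](OC(=O)/C=C/c1ccc(O[Si](C)(C)C(C)(C)C)c(O[Si](C)(C)C(C)(C)C)c1)[C@@H]1CC[C@H]([C@H](O[Si](C)(C)C(C)(C)C)[C@H]2CC=CC(=O)O2)O1 | intermediate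
26 | (1S)-1-[(2S,5R)-5-[(S)-hydroxy[(2R)-6-oxo-3,6-dihydro-2H-pyran-2-yl]methyl]oxolan-2-yl]ethyl (2E)-3-(3,4-dihydroxyphenyl)prop-2-enoate | C[C@H](OC(=O)/C=C/c1ccc(O)c(O)c1)[C@@H]1CC[C@H]([C@H](O)[C@H]2CC=CC(=O)O2)O1 | target

**Step count and risks**
Total step count: 17. Longest linear sequence: 16 steps (steps 1 to 14, 16 and 17); step 15 is a one-step side branch.

Steps most likely to fail:

Step 5 (Proposed new method). Dimerisation or decomposition of ylide 8 may outrun its slow addition to unactivated ethylene. The fallback uses known chemistry and sets out from 6. Triethylamine and excess tert-butyl acrylate in CH2Cl2 at rt (the established acrylate version of the cycloaddition) should give tert-butyl rac-4-methyl-2-oxo-8-oxabicyclo[3.2.1]oct-3-ene-6-carboxylate F1 as endo and exo isomers that converge later. CF3CO2H in CH2Cl2 should give the carboxylic acid F2. Coupling with 2-mercaptopyridine N-oxide (DCC, DMAP, dark) should give the Barton ester F3, and irradiation with tert-butyl thiol (Barton reductive decarboxylation) removes the carboxyl group and comes back to the route at 9.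

Step 7. The enzyme may discriminate the enantiomers too weakly, so that neither acetate nor remaining alcohol is enantiopure. The fallback sets out from 10. Esterification with (S)-2-methoxy-2-phenylacetic acid (DCC, DMAP, CH2Cl2) should give the separable diastereomers (1R,2R,5S)-4-methyl-8-oxabicyclo[3.2.1]oct-3-en-2-yl (S)-2-methoxy-2-phenylacetate F4 and (1S,2S,5R)-4-methyl-8-oxabicyclo[3.2.1]oct-3-en-2-yl (S)-2-methoxy-2-phenylacetate F5. After chromatography or crystallisation, methanolysis of F4 (K2CO3, MeOH) comes back to the route at 12.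

Step 14. Hydride delivery to the α-alkoxy methyl ketone may show poor facial selectivity if the ring oxygen disturbs catalyst control. The fallback sets out from 20. Chelation-controlled reduction with Zn(BH4)2 (Et2O, -78 °C) should give the erythro alcohol (6R)-6-[(S)-[(tert-butyldimethylsilyl)oxy][(2R,5S)-5-[(1R)-1-hydroxyethyl]oxolan-2-yl]methyl]-5,6-dihydro-2H-pyran-2-one F6. Mitsunobu esterification with acid 24 (PPh3, DIAD, toluene, 0 °C) inverts C11 and comes back to the route at 25, replacing steps 14 and 16.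

**Further compounds**
F1 | step 5 | tert-butyl rac-4-methyl-2-oxo-8-oxabicyclo[3.2.1]oct-3-ene-6-carboxylate (endo and exo isomers at the ester carbon) | CC1=CC(=O)[C@H]2CC(C(=O)OC(C)(C)C)[C@@H]1O2
F2 | step 5 | rac-4-methyl-2-oxo-8-oxabicyclo[3.2.1]oct-3-ene-6-carboxylic acid | CC1=CC(=O)[C@H]2CC(C(O)=O)[C@@H]1O2
F3 | step 5 | 2-thioxopyridin-1(2H)-yl rac-4-methyl-2-oxo-8-oxabicyclo[3.2.1]oct-3-ene-6-carboxylate (Barton ester) | CC1=CC(=O)[C@H]2CC(C(=O)ON3C=CC=CC3=S)[C@@H]1O2
F4 | step 7 | (1R,2R,5S)-4-methyl-8-oxabicyclo[3.2.1]oct-3-en-2-yl (S)-2-methoxy-2-phenylacetate | CC1=C[C@@H](OC(=O)[C@@H](OC)c2ccccc2)[C@H]2CC[C@@H]1O2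
F5 | step 7 | (1S,2S,5R)-4-methyl-8-oxabicyclo[3.2.1]oct-3-en-2-yl (S)-2-methoxy-2-phenylacetate | CC1=C[C@H](OC(=O)[C@@H](OC)c2ccccc2)[C@@H]2CC[C@H]1O2
F6 | step 14 | (6R)-6-[(S)-[(tert-butyldimethylsilyl)oxy][(2R,5S)-5-[(1R)-1-hydroxyethyl]oxolan-2-yl]methyl]-5,6-dihydro-2H-pyran-2-one | C[C@@H](O)[C@@H]1CC[C@H]([C@H](O[Si](C)(C)C(C)(C)C)[C@H]2CC=CC(=O)O2)O1
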